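The number I watch is a ratio: the D standing at the end of a run, divided by the Q charged. An engineer's first-order lag processes the same fraction of its input in a given time, whatever the input's size. So if D forms at a rate proportional to cQ, first order in Q, with G and the time held and no other source of Q, that ratio is the same at any charge of Q.

| flask | J | Q | G | remark | time |
|---|---|---|---|---|---|
| elm | 0.59 M | 0.34 equiv | 0.14 mol% | run made earlier |  |
| birch | 0.59 M | 0.75 equiv | 0.14 mol% | run made earlier |  |
| flask | 0.59 M | 0.500 equiv | 0.14 mol% |  | 25 h |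

| run | time / h | D / % | X / % |
|---|---|---|---|
| elm | 2.00 | 2.9 | 1.1 |
| elm | 6.00 | 3.3 | 2.1 |
| elm | 12.0 | 3.8 | 5.5 |
| elm | 20.0 | 4.5 | 8.4 |
| elm | 25.0 | 6.6 | 8.6 |
| birch | 2.00 | 0.5 | 0.9 |
| birch | 6.00 | 4.4 | 1.7 |
| birch | 12.0 | 5.7 | 4.2 |
| birch | 20.0 | 9.0 | 5.8 |
| birch | 25.0 | 9.0 | 6.0 |

(standard deviation of a reading: 1 percentage point)

* amount of D in percent of the J and Q together charged, at 2.5 h, 8.0 h, 15 h and 25 h

The readings are percent of J and Q together, so I multiply each by (1 + e)/e, with e the equivalents of Q. At 25.0 h, the elm run's 6.6% gives 26.0% and the birch run's 9.0% gives 21.0%. I carry their mean, 23.5%, as the ratio of D to charged Q at 25 h.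

Is one number enough? The gap of 5 percentage points stands against a scatter of 3.9 points in elm and 2.3 points in birch, so late in the runs it passes. At 12.0 h the two ratios read 15.0% and 13.3%, which also pass. At 2.00 h they read 11.4% and 1.17%, so I lean on no early value.

In the flask Q is 33.3% of the charge, so I expect 7.84% of D at 25 h. The forecast, reasoning that “More Q clearly speeds D formation”, gives 2.5%, 4.1%, 5.6% and 7.5%. My figure for the last point is higher than its 7.5%.

The flask gives 1.27%, 3.63%, 6.07% and 8.83%.

    J ⇌ Q (K = 0.840, k = 2.70 × 10⁻⁶ s⁻¹)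
    J + G → G + X (k = 0.00240 L mol⁻¹ s⁻¹)
    G + Q → G + D (k = 0.00540 L mol⁻¹ s⁻¹)
    2 G → Z (k = 0.00650 L mol⁻¹ s⁻¹)

Put through the carried reckoning, the flask's 8.83% gives a ratio of D to charged Q of 26.5%, close to 23.5%. Yet 90% of the charged Q still stands at 25.0 h, and J stands at 81% of its own charge.

(The runs stem from a simulated flask for substances that don't exist, and the scatter is random.)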